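**Plan**
1. Retrosynthetic cuts, in order: the O–Si bond on ring B; C4–C4a of the pyran (chromene numbering); O1–C2; ring A itself at C4a–C5 and C6–C7; last the C8–CH2 bond of the prenyl group.
2. Forward: dimedone is prenylated at its C2, converted to its bis(silyl enol ether) and combined with an ynoate that carries ring B. Diels–Alder addition and loss of isobutene give ring A with five substituents in place, so a saturated ring is substituted with control and only then aromatized.
3. The free 4-OH is etherified with a 1,1-dimethylpropargyl group, one thermal pericyclic cascade closes the pyran ring, and desilylation ends the route.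
4. Enabling feature: O1 sits on C8a, whose ortho neighbours are C8 (blocked by prenyl) and C4a (the only C–H of ring A). C4a=C8a–O1–C2–C3–C4 becomes a 3,3-sigmatropic array once C3–C4 is raised to the alkyne level, and the gem-dimethyl group on C2 speeds the shift.
5. The alkyne oxidation level is the only helper of the event. It is used up in the event itself (alkyne to cis-alkene by internal hydrogen transfer), with no reagent and no by-product.
6. Stereochemistry: the target has no stereocentre, C3=C4 is cis by ring constraint, and the prenyl double bond has no E/Z isomers.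

Key step: step 8

Remark: ring A is numbered as a benzoate until the pyran exists. Benzoate C1, C2, C3, C4, C5, C6 become chromene C6, C7, C8, C8a, C4a, C5.

**Step 1**
Reactants: 1 dimedone (5,5-dimethylcyclohexane-1,3-dione); 2 prenyl bromide (1-bromo-3-methylbut-2-ene)
Product: 3 5,5-dimethyl-2-(3-methylbut-2-enyl)cyclohexane-1,3-dione
Conditions: KOH (1.0 equiv), H2O, 0 °C to rt
Reagents that add atoms: prenyl bromide 2, CC(C)=CCBr
Why: C-alkylation of a cyclic 1,3-dione enolate, in which water shields the oxygen atoms by hydrogen bonding and the soft primary allylic bromide is attacked in SN2 fashion by C2, the only carbon between the two carbonyl groups, which fixes the later C8 position of the prenyl group.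

**Step 2**
Reactants: 3 5,5-dimethyl-2-(3-methylbut-2-enyl)cyclohexane-1,3-dione
Product: 4 5,5-dimethyl-2-(3-methylbut-2-enyl)-1,3-bis(trimethylsilyloxy)cyclohexa-1,3-diene
Conditions: TMSOTf (2.3 equiv), Et3N (3 equiv), Et2O, 0 °C to rt; pentane extraction, high vacuum, used crude
Reagents that add atoms: trimethylsilyl triflate, C[Si](C)(C)OS(=O)(=O)C(F)(F)F
Why: Soft enolization with a silyl triflate and a tertiary amine silylates both oxygen atoms, and the symmetrical bis(silyloxy)allyl cation loses a proton from either flanking CH2, which gives the same 1,3-bis(silyloxy)diene.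

**Step 3**
Reactants: 5 4-(4-hydroxyphenyl)butan-2-one
Product: 6 4-[4-(triisopropylsilyloxy)phenyl]butan-2-one
Conditions: TIPSCl, imidazole, DMF, rt
Reagents that add atoms: triisopropylsilyl chloride, CC(C)[Si](Cl)(C(C)C)C(C)C
Why: Standard silylation of a phenol, with a bulky silyl group that should withstand the lithium bases, the heat and the DBU of later steps and leave with fluoride at the end.

**Step 4**
Reactants: 6 4-[4-(triisopropylsilyloxy)phenyl]butan-2-one
Product: 8 1-(but-3-ynyl)-4-(triisopropylsilyloxy)benzene, via enol phosphate 7 (not isolated)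
Conditions: LDA (1.05 equiv), THF, −78 °C; ClP(O)(OEt)2, −78 °C to rt; LDA (2.3 equiv), −78 °C to rt; H2O
Reagents that add atoms: diethyl chlorophosphate, CCOP(=O)(Cl)OCC (its atoms stand in 7 only and leave again)
Why: Kinetic deprotonation at the methyl group, O-phosphorylation and base-induced β-elimination of the terminal enol phosphate is the established conversion of a methyl ketone to a terminal alkyne.

**Step 5**
Reactants: 8 1-(but-3-ynyl)-4-(triisopropylsilyloxy)benzene; 9 methyl chloroformate
Product: 10 methyl 5-[4-(triisopropylsilyloxy)phenyl]pent-2-ynoate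
Conditions: n-BuLi, THF, −78 °C; then 9, −78 to 0 °C
Reagents that add atoms: methyl chloroformate 9, COC(=O)Cl
Why: Deprotonation of the terminal alkyne and C-acylation with a chloroformate is the standard route to 2-ynoates, and the aryl silyl ether is inert at this temperature.

**Step 6**
Reactants: 4 5,5-dimethyl-2-(3-methylbut-2-enyl)-1,3-bis(trimethylsilyloxy)cyclohexa-1,3-diene; 10 methyl 5-[4-(triisopropylsilyloxy)phenyl]pent-2-ynoate
Product: 13 methyl 2,4-dihydroxy-3-(3-methylbut-2-enyl)-6-{2-[4-(triisopropylsilyloxy)phenyl]ethyl}benzoate, via bicyclooctadiene cycloadduct 11 (not isolated), via bis-TMS resorcylate 12 (not isolated)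
Conditions: 4 (2.5 equiv), neat, sealed tube, 160 °C; then MeOH, citric acid (cat.), rt
Reagents that add atoms: none
Why: Diels–Alder/retro-Diels–Alder benzannulation (Alder–Rickert reaction), in which the unsubstituted and most nucleophilic diene terminus bonds to the β-carbon of the ynoate, the adduct expels its CMe2–CH2 bridge as isobutene on aromatization under neutral conditions that spare the prenyl group, and methanolysis removes the two labile TMS groups while the TIPS ether stays.

**Step 7**
Reactants: 13 methyl 2,4-dihydroxy-3-(3-methylbut-2-enyl)-6-{2-[4-(triisopropylsilyloxy)phenyl]ethyl}benzoate; 14 3-chloro-3-methylbut-1-yne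
Product: 15 methyl 2-hydroxy-3-(3-methylbut-2-enyl)-4-(2-methylbut-3-yn-2-yloxy)-6-{2-[4-(triisopropylsilyloxy)phenyl]ethyl}benzoate
Conditions: 14 (1.5 equiv), CuCl2·2H2O (1 mol %), DBU (1.5 equiv), MeCN, 0 °C
Reagents that add atoms: 3-chloro-3-methylbut-1-yne 14, CC(C)(Cl)C#C
Why: Copper-catalysed O-alkylation of a phenol with a tertiary propargylic chloride, selective for the 4-OH because the 2-OH is hydrogen-bonded to the ester and flanked on both sides.

**Step 8**
Reactants: 15 methyl 2-hydroxy-3-(3-methylbut-2-enyl)-4-(2-methylbut-3-yn-2-yloxy)-6-{2-[4-(triisopropylsilyloxy)phenyl]ethyl}benzoate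
Product: 19 methyl 7-hydroxy-2,2-dimethyl-8-(3-methylbut-2-enyl)-5-{2-[4-(triisopropylsilyloxy)phenyl]ethyl}-2H-chromene-6-carboxylate, via allenyl dienone 16 (not isolated), via ortho-allenylphenol 17 (not isolated), via ortho-quinone methide 18 (not isolated)
Conditions: 1,2-dichlorobenzene (0.05 M), 170 °C, argon
Reagents that add atoms: none
Why: Heating starts an aromatic propargyl Claisen rearrangement in which the array C5=C4–O–CMe2–C≡CH shifts suprafacially, cutting O–CMe2 and joining the alkyne terminus to C5 to give dienone 16, which enolizes to allenylphenol 17. A 1,5-hydrogen shift from the new 4-OH to the central allene carbon gives the (Z)-ortho-quinone methide 18, and its disrotatory oxa-6π electrocyclization re-forms O–CMe2 and closes the pyran ring, so the net change from 15 to 19 is a 6-endo-dig addition of C5–H across the alkyne with C4–C4a of the chromene as the only new skeletal bond. The closest known reaction type is the thermal conversion of aryl 1,1-dimethylpropargyl ethers to 2,2-dimethyl-2H-chromenes, which the gem-dimethyl group accelerates. No stereocentre is created, since C5 of 16 is stereogenic only in passing and C3=C4 is cis by ring constraint. The step needs site selectivity between the two carbons ortho to O-4, and the substrate secures it because C3 carries the prenyl group, so a shift to C3 gives a dienone that cannot enolize and reverts, whereas C5 bears the only hydrogen of ring A. It also needs the right oxygen to close the ring, and only O-4 is ortho to the new side chain, the 2-OH being remote and hydrogen-bonded to the ester.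

**Step 9**
Reactants: 19 methyl 7-hydroxy-2,2-dimethyl-8-(3-methylbut-2-enyl)-5-{2-[4-(triisopropylsilyloxy)phenyl]ethyl}-2H-chromene-6-carboxylate
Product: 20 methyl 7-hydroxy-5-[2-(4-hydroxyphenyl)ethyl]-2,2-dimethyl-8-(3-methylbut-2-enyl)-2H-chromene-6-carboxylate (target)
Conditions: TBAF, AcOH (1:1), THF, 0 °C
Reagents that add atoms: none
Why: Fluoride cleavage of an aryl silyl ether under acetic acid buffering, to which the methyl ester, the chromene and the prenyl group are inert.

**Compound list**
1 | dimedone (5,5-dimethylcyclohexane-1,3-dione) | CC1(C)CC(=O)CC(=O)C1 | starting material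
2 | prenyl bromide (1-bromo-3-methylbut-2-ene) | CC(C)=CCBr | starting material
3 | 5,5-dimethyl-2-(3-methylbut-2-enyl)cyclohexane-1,3-dione | CC(C)=CCC1C(=O)CC(C)(C)CC1=O | intermediate
4 | 5,5-dimethyl-2-(3-methylbut-2-enyl)-1,3-bis(trimethylsilyloxy)cyclohexa-1,3-diene | C[Si](C)(C)OC1=C(CC=C(C)C)C(O[Si](C)(C)C)=CC(C)(C)C1 | intermediate
5 | 4-(4-hydroxyphenyl)butan-2-one | CC(=O)CCc1ccc(O)cc1 | starting material
6 | 4-[4-(triisopropylsilyloxy)phenyl]butan-2-one | CC(=O)CCc1ccc(O[Si](C(C)C)(C(C)C)C(C)C)cc1 | intermediate
7 | diethyl 4-[4-(triisopropylsilyloxy)phenyl]but-1-en-2-yl phosphate | C=C(CCc1ccc(O[Si](C(C)C)(C(C)C)C(C)C)cc1)OP(=O)(OCC)OCC | intermediate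
8 | 1-(but-3-ynyl)-4-(triisopropylsilyloxy)benzene | C#CCCc1ccc(O[Si](C(C)C)(C(C)C)C(C)C)cc1 | intermediate
9 | methyl chloroformate | COC(=O)Cl | starting material
10 | methyl 5-[4-(triisopropylsilyloxy)phenyl]pent-2-ynoate | COC(=O)C#CCCc1ccc(O[Si](C(C)C)(C(C)C)C(C)C)cc1 | intermediate
11 | methyl 8,8-dimethyl-6-(3-methylbut-2-enyl)-3-{2-[4-(triisopropylsilyloxy)phenyl]ethyl}-1,5-bis(trimethylsilyloxy)bicyclo[2.2.2]octa-2,5-diene-2-carboxylate (racemic) | COC(=O)C1=C(CCc2ccc(O[Si](C(C)C)(C(C)C)C(C)C)cc2)C2C(O[Si](C)(C)C)=C(CC=C(C)C)C1(O[Si](C)(C)C)CC2(C)C | intermediate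
12 | methyl 3-(3-methylbut-2-enyl)-6-{2-[4-(triisopropylsilyloxy)phenyl]ethyl}-2,4-bis(trimethylsilyloxy)benzoate | COC(=O)c1c(O[Si](C)(C)C)c(CC=C(C)C)c(O[Si](C)(C)C)cc1CCc1ccc(O[Si](C(C)C)(C(C)C)C(C)C)cc1 | intermediate
13 | methyl 2,4-dihydroxy-3-(3-methylbut-2-enyl)-6-{2-[4-(triisopropylsilyloxy)phenyl]ethyl}benzoate | COC(=O)c1c(O)c(CC=C(C)C)c(O)cc1CCc1ccc(O[Si](C(C)C)(C(C)C)C(C)C)cc1 | intermediate
14 | 3-chloro-3-methylbut-1-yne | CC(C)(Cl)C#C | starting material
15 | methyl 2-hydroxy-3-(3-methylbut-2-enyl)-4-(2-methylbut-3-yn-2-yloxy)-6-{2-[4-(triisopropylsilyloxy)phenyl]ethyl}benzoate | COC(=O)c1c(O)c(CC=C(C)C)c(OC(C)(C)C#C)cc1CCc1ccc(O[Si](C(C)C)(C(C)C)C(C)C)cc1 | intermediate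
16 | methyl 2-hydroxy-5-(3-methylbuta-1,2-dienyl)-3-(3-methylbut-2-enyl)-4-oxo-6-{2-[4-(triisopropylsilyloxy)phenyl]ethyl}cyclohexa-1(6),2-diene-1-carboxylate (racemic) | COC(=O)C1=C(CCc2ccc(O[Si](C(C)C)(C(C)C)C(C)C)cc2)C(C=C=C(C)C)C(=O)C(CC=C(C)C)=C1O | intermediate
17 | methyl 2,4-dihydroxy-5-(3-methylbuta-1,2-dienyl)-3-(3-methylbut-2-enyl)-6-{2-[4-(triisopropylsilyloxy)phenyl]ethyl}benzoate | COC(=O)c1c(O)c(CC=C(C)C)c(O)c(C=C=C(C)C)c1CCc1ccc(O[Si](C(C)C)(C(C)C)C(C)C)cc1 | intermediate
18 | methyl (5Z)-2-hydroxy-3-(3-methylbut-2-enyl)-5-(3-methylbut-2-enylidene)-4-oxo-6-{2-[4-(triisopropylsilyloxy)phenyl]ethyl}cyclohexa-1(6),2-diene-1-carboxylate | CC(C)=C/C=C1\C(=O)C(CC=C(C)C)=C(O)C(C(=O)OC)=C1CCc1ccc(O[Si](C(C)C)(C(C)C)C(C)C)cc1 | intermediate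
19 | methyl 7-hydroxy-2,2-dimethyl-8-(3-methylbut-2-enyl)-5-{2-[4-(triisopropylsilyloxy)phenyl]ethyl}-2H-chromene-6-carboxylate | COC(=O)c1c(O)c(CC=C(C)C)c2c(c1CCc1ccc(O[Si](C(C)C)(C(C)C)C(C)C)cc1)C=CC(C)(C)O2 | intermediate
20 | methyl 7-hydroxy-5-[2-(4-hydroxyphenyl)ethyl]-2,2-dimethyl-8-(3-methylbut-2-enyl)-2H-chromene-6-carboxylate | COC(=O)c1c(O)c(CC=C(C)C)c2c(c1CCc1ccc(O)cc1)C=CC(C)(C)O2 | target

**Total step count:** 9. **Longest linear sequence:** 7 steps (5 → 6 → 8 → 10 → 13 → 15 → 19 → 20).

**Steps most likely to fail**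

**Step 6.**
- What may go wrong: the cycloaddition of a β-alkyl ynoate with a diene that carries a substituent on every carbon but one may be too slow, so hydrolysis or decomposition of the diene could overtake it.
- Fallback: the prenyl group is taken off the diene and brought in after ring A exists. The fallback sets out from 10 and comes back at 13.
- Diene: dimedone 1 is silylated as in step 2 to 5,5-dimethyl-1,3-bis(trimethylsilyloxy)cyclohexa-1,3-diene F1.
- Benzannulation: F1 is heated with 10 (neat, 150 °C). The reaction should pass through the bicyclooctadiene cycloadduct F2 and the bis(trimethylsilyl) ether F3. Methanolysis then gives methyl 2,4-dihydroxy-6-{2-[4-(triisopropylsilyloxy)phenyl]ethyl}benzoate F4.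
- Prenyl transfer: the free 4-OH of F4 is alkylated with tert-butyl 2-methylbut-3-en-2-yl carbonate and Pd(PPh3)4 (zerovalent palladium, THF, 0 °C, phenoxide attack at the tertiary end of the π-allyl complex) to the 1,1-dimethylallyl ether F5. An aromatic Claisen rearrangement (toluene, 110 °C) should then carry the allyl unit with inversion to C3, the ortho position favoured by the bond fixation of the chelated salicylate, and give 13.

**Step 7.**
- What may go wrong: O-alkylation next to the prenyl group may be slow. The tertiary chloride may be lost by elimination to the enyne, the 2-OH may be alkylated as well, and the silyl ether may be lost to DBU.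
- Fallback: the propargyl ether is given up and the five-carbon unit is brought in as an aldehyde. The fallback sets out from 13 and comes back at 19.
- 13 is condensed with 3-methylbut-2-enal (ethylenediammonium diacetate cat., xylene, 130 °C). C5, the only free ring carbon, attacks the activated aldehyde, loss of water gives quinone methide 18 in the flask, and 18 closes to 19.
- This fallback makes no compound outside the list (F0).

**Step 8.**
- What may go wrong: the shift may run to the blocked ortho carbon and be followed by an internal cycloaddition of the allene onto the dienone. Alternatively the tertiary propargyl group may be lost thermally before the shift to the hindered C5 takes place.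
- Fallback: the pericyclic path is replaced by an electrophilic one at room temperature. The fallback sets out from 15 and comes back at 19.
- Ph3PAuNTf2 (monovalent gold, 3 mol %, CH2Cl2, rt) activates the alkyne as a π-acid, and C5 attacks its terminus directly in a 6-endo-dig Friedel–Crafts-type hydroarylation. O–CMe2 is never cut and no allene or dienone is formed.
- This fallback makes no compound outside the list (F0).

**Further compounds**
F1 | step 6 | 5,5-dimethyl-1,3-bis(trimethylsilyloxy)cyclohexa-1,3-diene | C[Si](C)(C)OC1=CC(O[Si](C)(C)C)=CC(C)(C)C1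
F2 | step 6 | methyl 8,8-dimethyl-3-{2-[4-(triisopropylsilyloxy)phenyl]ethyl}-1,5-bis(trimethylsilyloxy)bicyclo[2.2.2]octa-2,5-diene-2-carboxylate (racemic) | COC(=O)C1=C(CCc2ccc(O[Si](C(C)C)(C(C)C)C(C)C)cc2)C2C(O[Si](C)(C)C)=CC1(O[Si](C)(C)C)CC2(C)C
F3 | step 6 | methyl 6-{2-[4-(triisopropylsilyloxy)phenyl]ethyl}-2,4-bis(trimethylsilyloxy)benzoate | COC(=O)c1c(O[Si](C)(C)C)cc(O[Si](C)(C)C)cc1CCc1ccc(O[Si](C(C)C)(C(C)C)C(C)C)cc1
F4 | step 6 | methyl 2,4-dihydroxy-6-{2-[4-(triisopropylsilyloxy)phenyl]ethyl}benzoate | COC(=O)c1c(O)cc(O)cc1CCc1ccc(O[Si](C(C)C)(C(C)C)C(C)C)cc1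
F5 | step 6 | methyl 2-hydroxy-4-(2-methylbut-3-en-2-yloxy)-6-{2-[4-(triisopropylsilyloxy)phenyl]ethyl}benzoate | COC(=O)c1c(O)cc(OC(C)(C)C=C)cc1CCc1ccc(O[Si](C(C)C)(C(C)C)C(C)C)cc1
F0 | step 7 | none | none
F0 | step 8 | none | none
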